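**Retrosynthetic overview**

1. Steroid-type numbering is used: ring A = C1–C5/C10, ring B = C5–C10, ring C = C8/C9/C11–C14, ring D = C13–C16, and C19 is the lactone carbonyl on C10. The plan rests on ring C. It is a cyclohexene with three adjacent fully substituted carbons (C8, C14, C13), and its C13–C14 bond is also an edge of four-membered ring D, so that bond can be delivered as the C=C of a cyclobutenone.
2. 34 ⇒ 33 ⇒ 32 ⇒ 31 ⇒ 30. The C16–OH is unmasked last, the C11=C12 alkene comes from a C11 ketone through its C12-side enol triflate, and H9 comes from protonation of a C9=C11 enol silane.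
3. 30 ⇒ 19 + 29. A Diels–Alder disconnection of C8–C14 and C12–C13 (ring C) gives the AB-lactone silyloxydiene and an enantiopure ring D cyclobutenone ester.
4. 19 ⇒ 15 ⇒ 13 ⇒ 8 ⇒ 6 ⇒ 1 + 4. C9–C11 comes from an enol triflate and propanal, O6–C19 from bromolactonisation of the 5-ene ester, and ring A from a Robinson annulation. 29 ⇒ 20, in which the squarate ring becomes ring D.
5. Ring order: B (bought in 1) and D (bought in 20), then A (step 3), the lactone (step 6) and C (step 23).

Key step: step 23

Convention: "lower face" is the face that carries C19 (in 34 also O6, the C8 and C13 methyl groups, CO2Me and C16–OH). "Upper face" is the face of H5, H9, C3–OAc and the C16 methyl group.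
Assumption: C8 in 14 and C11 in 17 should form as epimer mixtures and are written without configuration, because both carbons become sp2 one step later.

**Diene fragment (steps 1–15)**

Step 1
Reactants: 1 cyclohexane-1,3-dione
Product: 3 methyl 2-hydroxy-6-oxocyclohex-1-ene-1-carboxylate, via enol carbonate 2 (not isolated)
Conditions: ClCO2Me, Et3N (2.2 equiv), CH2Cl2, 0 °C; then DMAP (20 mol %), rt; 1 M HCl work-up
Reagents that add atoms: methyl chloroformate, COC(=O)Cl
Why: O-acylation followed by DMAP-catalysed O-to-C carboxyl transfer (the acyl-migration route from enol esters of cyclic 1,3-diones to 2-acyl-1,3-diones) should be pulled to the C-acylated product, because only that product is deprotonated by Et3N to a chelated tricarbonyl enolate.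

Step 2
Reactants: 3 methyl 2-hydroxy-6-oxocyclohex-1-ene-1-carboxylate; 4 methyl vinyl ketone
Product: 5 methyl 2,6-dioxo-1-(3-oxobutyl)cyclohexane-1-carboxylate (achiral)
Conditions: Et3N (10 mol %), MeCN, rt
Reagents that add atoms: none
Why: Amine-catalysed Michael addition of the soft, fully enolised tricarbonyl nucleophile to the unhindered enone builds the quaternary carbon (future C10) under conditions too mild for retro-Claisen cleavage.

Step 3
Reactants: 5 triketo ester
Product: 6 methyl (S)-1,6-dioxo-2,3,4,6,7,8-hexahydronaphthalene-8a(1H)-carboxylate (C3 enone, C4=C5, C9 ketone, C10–CO2Me)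
Conditions: D-proline (20 mol %), DMSO, rt; recrystallisation
Reagents that add atoms: none
Why: In this enamine-mediated intramolecular aldol condensation (Hajos–Parrish–Eder–Sauer–Wiechert reaction, the second half of a Robinson annulation) D-proline steers the side-chain enamine onto one of the two enantiotopic ring carbonyls, in the sense that gives (R)-Wieland–Miescher ketone in the methyl series, and so sets C10 (labelled S here only because CO2Me outranks the ring carbons).

Step 4
Reactants: 6 enedione ester
Product: 7 C9 ethylene ketal of 6 (enone untouched)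
Conditions: TMSOCH2CH2OTMS, TMSOTf (5 mol %), CH2Cl2, −78 → −20 °C
Reagents that add atoms: 1,2-bis(trimethylsilyloxy)ethane, C[Si](C)(C)OCCO[Si](C)(C)C
Why: Ketalisation with the bis-silyl glycol under TMSOTf catalysis (Noyori conditions) is kinetically selective for a saturated ketone over an enone, as in the parent Wieland–Miescher ketone, and masks C9 for the base and hydride steps that follow.

Step 5
Reactants: 7 enone ketal
Product: 8 4,4-dimethyl-5(6)-en-3-one ester ketal
Conditions: KOtBu (2.5 equiv), t-BuOH/THF, 0 °C; MeI, 0 °C → rt
Reagents that add atoms: iodomethane, CI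
Why: Deconjugative double α-alkylation through the extended C3–C6 dienolate is the standard route from a Wieland–Miescher ketal to a 4,4-dimethyl-5-en-3-one, and it installs the gem-dimethyl group while moving the alkene to C5=C6 next to the angular ester, which has no α-hydrogen.

Step 6
Reactants: 8 5-ene ester
Product: 9 5-bromo-6,19-lactone (C19(=O)–O–C6 bridge on the lower face, Br on C5 on the upper face, C3 ketone, C9 dioxolane)
Conditions: NBS, THF/H2O (4:1), 0 °C → rt, dark
Reagents that add atoms: N-bromosuccinimide, O=C1CCC(=O)N1Br; water, O
Why: In this bromolactonisation the bromonium ion on the upper face (anti to the axial C10 ester) is opened trans-diaxially at C6 by the ester carbonyl oxygen (or by water, whose 6-OH then lactonises onto the 1,3-diaxial ester), which is the 5-bromo-6-oxy regiochemistry that 5-ene steroids show with hypobromous acid, so O6 is fixed on the lower face and Br on the upper face of C5.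

Step 7
Reactants: 9 bromolactone
Product: 10 trans-fused keto lactone ketal (H5 on the upper face)
Conditions: Bu3SnH, AIBN (cat.), toluene, 80 °C
Reagents that add atoms: none
Why: In this radical chain dehalogenation the tertiary C5 radical should take hydrogen on the upper face, axial to both rings, because the lower lobe is flanked by C19, O6 and the axial C4 methyl group, which gives the trans A/B fusion, and zinc is avoided because it would eliminate back to the alkene.

Step 8
Reactants: 10 C3 ketone
Product: 11 axial C3 alcohol (OH on the upper face, anti to C19)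
Conditions: LiBH(s-Bu)3, THF, −78 °C; then AcOH
Reagents that add atoms: none
Why: A bulky trialkylborohydride reduces a 4,4-dimethyl-3-ketone in a trans-decalin chair by equatorial attack, as in the preparation of 3-epi triterpenoids, so the axial alcohol should form while lactone and ketal stay inert at −78 °C.

Step 9
Reactants: 11 alcohol
Product: 12 C3 acetate
Conditions: Ac2O, DMAP, pyridine, CH2Cl2, rt
Reagents that add atoms: acetic anhydride, CC(=O)OC(C)=O
Why: DMAP-catalysed acylation (nucleophilic catalysis) is strong enough for the hindered axial alcohol next to the gem-dimethyl carbon and touches nothing else.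

Step 10
Reactants: 12 ketal acetate
Product: 13 AB keto lactone (C9 ketone)
Conditions: TFA/H2O (10:1), CH2Cl2, rt
Reagents that add atoms: water, O
Why: Acid-catalysed ketal hydrolysis frees the C9 ketone, and both the acetate and the lactone, whose α-carbon C10 is quaternary, tolerate aqueous TFA at room temperature.

Step 11
Reactants: 13 keto lactone
Product: 14 8-methyl keto lactone (C8 epimers)
Conditions: LiN(SiMe3)2 (1.05 equiv), THF, −78 °C; MeI, DMPU, −78 → −20 °C
Reagents that add atoms: iodomethane, CI
Why: In this kinetic enolate alkylation C9 can enolise only towards C8 because C10 is quaternary, and the ketone is several pK units more acidic than the acetate, so one equivalent of amide base at −78 °C should be selective.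

Step 12
Reactants: 14 8-methyl ketone
Product: 15 C9 enol triflate (C8=C9, methyl on C8)
Conditions: KN(SiMe3)2, THF, −78 °C; N-(5-chloro-2-pyridyl)triflimide, −78 → 0 °C
Reagents that add atoms: N-(5-chloro-2-pyridyl)bis(trifluoromethanesulfonimide), FC(F)(F)S(=O)(=O)N(c1ccc(Cl)cn1)S(=O)(=O)C(F)(F)F
Why: O-sulfonylation of the only possible (C8=C9) potassium enolate is standard enol triflate synthesis and erases the C8 stereocentre.

Step 13
Reactants: 15 enol triflate; 16 propanal
Product: 17 C11 allylic alcohol (C11 epimers)
Conditions: CrCl2 (4 equiv), NiCl2 (2 mol %), DMF, rt → 45 °C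
Reagents that add atoms: none
Why: In the Nozaki–Hiyama–Kishi coupling, nickel-catalysed formation of the alkenylchromium species and its addition to the small aldehyde form C9–C11 and tolerate lactone and acetate fully.

Step 14
Reactants: 17 allylic alcohol
Product: 18 ethyl enone (C8=C9–C11(=O)–CH2CH3)
Conditions: Dess–Martin periodinane, NaHCO3, CH2Cl2, rt
Reagents that add atoms: none
Why: Dess–Martin oxidation under buffered neutral conditions gives the enone without moving the tetrasubstituted alkene.

Step 15
Reactants: 18 ethyl enone
Product: 19 AB-lactone (Z)-2-silyloxydiene (C8=C9–C11(OTBS)=C12H–CH3, C12 methyl cis to OTBS)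
Conditions: TBSOTf, Et3N, CH2Cl2, 0 °C
Reagents that add atoms: tert-butyldimethylsilyl triflate, CC(C)(C)[Si](C)(C)OS(=O)(=O)C(F)(F)F
Why: Soft enolisation (silyl triflate with a tertiary amine) removes an α′-hydrogen at C12 rather than a γ-hydrogen because the carbonyl is twisted out of conjugation with the tetrasubstituted alkene, and the Z enol silane should form because the E isomer would press the C12 methyl group against C9 and its substituents (allylic 1,3-strain).

**Dienophile fragment (steps 16–22)**

Step 16
Reactants: 20 dimethyl squarate
Product: 22 3-methoxycyclobut-3-ene-1,2-dione, via hydroxycyclobutenone 21 (not isolated)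
Conditions: LiAlH(OtBu)3, THF, −78 → −20 °C; then 2 M HCl, CH2Cl2, rt
Reagents that add atoms: water, O
Why: Mono-reduction of one squarate carbonyl, then acid-induced loss of water and hydrolysis of the methoxy-stabilised cyclobutenyl cation, is the established route from dialkyl squarates to semisquarates.

Step 17
Reactants: 22 methyl semisquarate
Product: 23 rac-4-hydroxy-3-methoxy-4-methylcyclobut-2-en-1-one
Conditions: MeLi, THF, −78 °C; then AcOH
Reagents that add atoms: methyllithium, [Li]C
Why: 1,2-Addition takes place at the ketone-like carbonyl next to C–OMe and not at the vinylogous-ester carbonyl, which is the usual regiochemistry of alkoxycyclobutenediones, and it creates the future C16 carbinol as a racemate.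

Step 18
Reactants: 23 tertiary alcohol
Product: 24 rac-4-(tert-butyldimethylsilyloxy)-3-methoxy-4-methylcyclobut-2-en-1-one
Conditions: TBSOTf, 2,6-lutidine, CH2Cl2, 0 °C
Reagents that add atoms: tert-butyldimethylsilyl triflate, CC(C)(C)[Si](C)(C)OS(=O)(=O)C(F)(F)F
Why: Silylation of a tertiary alcohol with the silyl triflate and a hindered pyridine is standard and installs the bulky group that later shields one face of ring D.

Step 19
Reactants: 24 vinylogous ester
Product: 25 rac-4-(tert-butyldimethylsilyloxy)-2-iodo-3-methoxy-4-methylcyclobut-2-en-1-one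
Conditions: NIS, MeCN, rt, dark
Reagents that add atoms: N-iodosuccinimide, O=C1CCC(=O)N1I
Why: Electrophilic α-iodination of a β-alkoxy enone (iodonium attack at the nucleophilic α-carbon of the push–pull alkene, then loss of the proton) places the halogen on the future C14.

Step 20
Reactants: 25 iodo vinylogous ester
Product: 27 rac-4-(tert-butyldimethylsilyloxy)-2-iodo-3,4-dimethylcyclobut-2-en-1-one, via tertiary carbinol 26 (not isolated)
Conditions: MeMgBr, THF, −78 → −40 °C; then 1 M HCl, 0 °C
Reagents that add atoms: methylmagnesium bromide, C[Mg]Br; water, O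
Why: In this Stork–Danheiser-type carbonyl transposition the Grignard reagent adds 1,2 without exchanging with the alkenyl iodide at low temperature, acid-induced ionisation and hydrolysis then give the β-methyl α-iodo enone, and any direct addition–elimination at C–OMe converges on the same racemic product.

Step 21
Reactants: 27 racemic iodo enone
Product: 28 (S)-4-(tert-butyldimethylsilyloxy)-2-iodo-3,4-dimethylcyclobut-2-en-1-one
Conditions: preparative SFC, amylose tris(3,5-dimethylphenylcarbamate) phase, CO2/i-PrOH, 35 °C
Reagents that add atoms: none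
Why: Resolution by chromatography on a chiral stationary phase should deliver the enantiomer with the S configuration at the future C16, to be assigned by anomalous-dispersion X-ray analysis, which the iodine atom makes possible.

Step 22
Reactants: 28 (S)-iodo enone
Product: 29 methyl (3S)-3-(tert-butyldimethylsilyloxy)-2,3-dimethyl-4-oxocyclobut-1-ene-1-carboxylate
Conditions: PdCl2(PPh3)2 (5 mol %), CO (1 atm), MeOH (5 equiv), i-Pr2NEt, THF, rt → 40 °C
Reagents that add atoms: carbon monoxide, [C-]#[O+]; methanol, CO
Why: Palladium-catalysed alkoxycarbonylation (oxidative addition of the activated alkenyl iodide to zerovalent palladium, CO insertion, methanolysis of the acylpalladium) runs near room temperature for α-iodo enones, well below the temperature at which 4-oxy-cyclobutenones open to vinylketenes, and leaves C16 untouched.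

**Union and endgame (steps 23–27)**

Step 23
Reactants: 19 AB-lactone (Z)-silyloxydiene; 29 ring D cyclobutenone ester
Product: 30 tetracyclic adduct with a C9=C11 enol silane (C8–CH3, C13–CH3 and C14–CO2Me on the lower face; C12–CH3 and C16–CH3 on the upper face; C16–OTBS on the lower face)
Conditions: EtAlCl2 (2.5 equiv), 2,6-di-tert-butylpyridine (0.2 equiv), CH2Cl2, −78 → −20 °C
Reagents that add atoms: none
Why: EtAlCl2 binds the C15 ketone and the C14 ester of 29 and lowers the LUMO of the strained C13=C14 bond, so a concerted but highly asynchronous [4+2] cycloaddition should set in, in which the nucleophilic C12 end of the silyl dienol ether bonds first to C13 (the β-carbon of the enone ester) and C8–C14 bonding follows in the same event. The closest known reaction type is the Lewis-acid-promoted Diels–Alder reaction of cyclobutenones and of 2-alkoxycarbonyl-cycloalkenones with 2-silyloxydienes; the extension asked for here is a dienophile C=C bond without hydrogen, offset by release of ring strain on rehybridisation of C13 and C14 and by the double activation. Ring C is closed as a six-membered ring by suprafacial addition of C13=C14 across the termini C8 and C12 of the s-cis diene, with ring D carried in intact as the fused four-membered ring. C8 is controlled by the lactone bridge, whose C19 and O6 stand 1,3-diaxial to C8 on the lower face, so C14 bonds from the upper face and the C8 methyl group is pushed to the lower face. C13 and C14 are controlled by the C16 OTBS group, which leaves only the methyl-bearing face of the cyclobutenone open, together with the endo placement of the C15 carbonyl over C9–C11, which puts CO2Me and the C13 methyl group on the same side as the C8 methyl group; C12 follows from the Z enol-silane geometry (methyl outside, hence cis to C16) and is erased in step 25. The step therefore needs regioselectivity (C11 silyloxy donor against the β-carbon C13), endo selectivity (ring D ketone) and facial selectivity on both partners (lactone bridge, OTBS), and only the S enantiomer of 29 meets all of these at once with 19.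

Step 24
Reactants: 30 enol silane adduct
Product: 31 C11 ketone (H9 on the upper face, trans B/C; C12 as in 30)
Conditions: TFA (3 equiv), CH2Cl2/H2O (20:1), 0 °C
Reagents that add atoms: none
Why: In this protodesilylation of the enol silane the proton should reach C9 from the upper face because the lower face is covered by the C8 methyl group and C19, which gives the trans B/C fusion that is also the more stable one, and the hindered tertiary C16 silyl ether survives the short acid treatment.

Step 25
Reactants: 31 C11 ketone
Product: 32 C11 enol triflate (C11(OTf)=C12–CH3)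
Conditions: KN(SiMe3)2 (1.1 equiv), THF, −78 °C; N-(5-chloro-2-pyridyl)triflimide, −78 °C
Reagents that add atoms: N-(5-chloro-2-pyridyl)bis(trifluoromethanesulfonimide), FC(F)(F)S(=O)(=O)N(c1ccc(Cl)cn1)S(=O)(=O)C(F)(F)F
Why: In this kinetic enolate formation and O-triflation C15 has no α-hydrogen and H9 is buried between the quaternary carbons C8 and C10, so the amide base should take H12, and at −78 °C the endocyclic C13–C14 bond lies near the nodal plane of the enolate, which keeps retro-Michael cleavage slow.

Step 26
Reactants: 32 enol triflate
Product: 33 C16 silyl ether of the target (C11H=C12–CH3)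
Conditions: Pd(PPh3)4 (10 mol %), HCO2H, Et3N, DMF, 60 °C
Reagents that add atoms: none
Why: Palladium-catalysed formate reduction of an enol triflate (oxidative addition, formate exchange, decarboxylation to a palladium hydride, reductive elimination) replaces OTf by H without moving the double bond.

Step 27
Reactants: 33 silyl ether
Product: 34 penicimeroterpenoid B
Conditions: HF·pyridine, THF, 0 °C → rt
Reagents that add atoms: none
Why: Fluoride-mediated silyl ether cleavage in an acidic medium frees the tertiary C16 alcohol without exposing the α-hydroxy β-keto ester cyclobutanone, the acetate or the lactone to base.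

**Compound list**

1 | cyclohexane-1,3-dione | O=C1CCCC(=O)C1 | starting material
2 | methyl 3-oxocyclohex-1-en-1-yl carbonate | COC(=O)OC1=CC(=O)CCC1 | intermediate
3 | methyl 2-hydroxy-6-oxocyclohex-1-ene-1-carboxylate | COC(=O)C1=C(O)CCCC1=O | intermediate
4 | methyl vinyl ketone | CC(=O)C=C | starting material
5 | methyl 2,6-dioxo-1-(3-oxobutyl)cyclohexane-1-carboxylate | COC(=O)C1(CCC(C)=O)C(=O)CCCC1=O | intermediate
6 | methyl (S)-1,6-dioxo-2,3,4,6,7,8-hexahydronaphthalene-8a(1H)-carboxylate | COC(=O)[C@@]12CCC(=O)C=C1CCCC2=O | intermediate
7 | C9 ethylene ketal of 6 | COC(=O)[C@@]12CCC(=O)C=C1CCCC21OCCO1 | intermediate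
8 | 4,4-dimethyl-5(6)-en-3-one ester ketal | COC(=O)[C@@]12CCC(=O)C(C)(C)C1=CCCC21OCCO1 | intermediate
9 | 5-bromo-6,19-lactone, C3 ketone, C9 ketal | O=C1O[C@H]2CCC3(OCCO3)[C@@]14CCC(=O)C(C)(C)[C@@]24Br | intermediate
10 | trans-fused 6,19-lactone, C3 ketone, C9 ketal | O=C1O[C@H]2CCC3(OCCO3)[C@@]14CCC(=O)C(C)(C)[C@@H]24 | intermediate
11 | axial C3 alcohol | O=C1O[C@H]2CCC3(OCCO3)[C@@]14CC[C@H](O)C(C)(C)[C@@H]24 | intermediate
12 | C3 acetate, C9 ketal | O=C1O[C@H]2CCC3(OCCO3)[C@@]14CC[C@H](OC(C)=O)C(C)(C)[C@@H]24 | intermediate
13 | AB keto lactone (C9 ketone) | O=C1O[C@H]2CCC(=O)[C@@]14CC[C@H](OC(C)=O)C(C)(C)[C@@H]24 | intermediate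
14 | 8-methyl keto lactone (C8 epimers) | O=C1O[C@H]2CC(C)C(=O)[C@@]14CC[C@H](OC(C)=O)C(C)(C)[C@@H]24 | intermediate
15 | C9 enol triflate | O=C1O[C@H]2CC(C)=C(OS(=O)(=O)C(F)(F)F)[C@@]14CC[C@H](OC(C)=O)C(C)(C)[C@@H]24 | intermediate
16 | propanal | CCC=O | starting material
17 | C11 allylic alcohol (C11 epimers) | O=C1O[C@H]2CC(C)=C(C(O)CC)[C@@]14CC[C@H](OC(C)=O)C(C)(C)[C@@H]24 | intermediate
18 | ethyl enone | O=C1O[C@H]2CC(C)=C(C(=O)CC)[C@@]14CC[C@H](OC(C)=O)C(C)(C)[C@@H]24 | intermediate
19 | AB-lactone (Z)-silyloxydiene | C/C=C(\O[Si](C)(C)C(C)(C)C)C=1[C@]23CC[C@H](OC(C)=O)C(C)(C)[C@H]2[C@H](CC=1C)OC3=O | intermediate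
20 | dimethyl squarate | COC1=C(OC)C(=O)C1=O | starting material
21 | 4-hydroxy-2,3-dimethoxycyclobut-2-en-1-one | COC1=C(OC)C(=O)C1O | intermediate
22 | 3-methoxycyclobut-3-ene-1,2-dione | COC1=CC(=O)C1=O | intermediate
23 | rac-4-hydroxy-3-methoxy-4-methylcyclobut-2-en-1-one | COC1=CC(=O)C1(C)O | intermediate
24 | rac-4-(tert-butyldimethylsilyloxy)-3-methoxy-4-methylcyclobut-2-en-1-one | COC1=CC(=O)C1(C)O[Si](C)(C)C(C)(C)C | intermediate
25 | rac-4-(tert-butyldimethylsilyloxy)-2-iodo-3-methoxy-4-methylcyclobut-2-en-1-one | COC1=C(I)C(=O)C1(C)O[Si](C)(C)C(C)(C)C | intermediate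
26 | 4-(tert-butyldimethylsilyloxy)-2-iodo-3-methoxy-1,4-dimethylcyclobut-2-en-1-ol | COC1=C(I)C(C)(O)C1(C)O[Si](C)(C)C(C)(C)C | intermediate
27 | rac-4-(tert-butyldimethylsilyloxy)-2-iodo-3,4-dimethylcyclobut-2-en-1-one | CC1=C(I)C(=O)C1(C)O[Si](C)(C)C(C)(C)C | intermediate
28 | (S)-4-(tert-butyldimethylsilyloxy)-2-iodo-3,4-dimethylcyclobut-2-en-1-one | CC1=C(I)C(=O)[C@@]1(C)O[Si](C)(C)C(C)(C)C | intermediate
29 | methyl (3S)-3-(tert-butyldimethylsilyloxy)-2,3-dimethyl-4-oxocyclobut-1-ene-1-carboxylate | COC(=O)C1=C(C)[C@](C)(O[Si](C)(C)C(C)(C)C)C1=O | intermediate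
30 | tetracyclic Diels–Alder adduct, C9=C11 enol silane | COC(=O)[C@@]12C(=O)[C@@](C)(O[Si](C)(C)C(C)(C)C)[C@]1(C)[C@H](C)C(O[Si](C)(C)C(C)(C)C)=C1[C@]34CC[C@H](OC(C)=O)C(C)(C)[C@H]3[C@H](C[C@@]12C)OC4=O | intermediate
31 | tetracyclic C11 ketone | COC(=O)[C@@]12C(=O)[C@@](C)(O[Si](C)(C)C(C)(C)C)[C@]1(C)[C@H](C)C(=O)[C@H]1[C@]34CC[C@H](OC(C)=O)C(C)(C)[C@H]3[C@H](C[C@@]12C)OC4=O | intermediate
32 | C11 enol triflate | COC(=O)[C@@]12C(=O)[C@@](C)(O[Si](C)(C)C(C)(C)C)[C@]1(C)C(C)=C(OS(=O)(=O)C(F)(F)F)[C@H]1[C@]34CC[C@H](OC(C)=O)C(C)(C)[C@H]3[C@H](C[C@@]12C)OC4=O | intermediate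
33 | C16 O-TBS penicimeroterpenoid B | COC(=O)[C@@]12C(=O)[C@@](C)(O[Si](C)(C)C(C)(C)C)[C@]1(C)C(C)=C[C@H]1[C@]34CC[C@H](OC(C)=O)C(C)(C)[C@H]3[C@H](C[C@@]12C)OC4=O | intermediate
34 | penicimeroterpenoid B | COC(=O)[C@@]12C(=O)[C@@](C)(O)[C@]1(C)C(C)=C[C@H]1[C@]34CC[C@H](OC(C)=O)C(C)(C)[C@H]3[C@H](C[C@@]12C)OC4=O | target

**Step count**

Total step count: 27 (15 to diene 19, 7 to dienophile 29, 5 from the union onwards).
Longest linear sequence: 20 steps (steps 1–15, then 23–27).

**Steps most likely to fail**

1. Step 23.
   - What may go wrong: The diene may not reach the s-cis geometry, because the C8 methyl group is an inside substituent and both C9 and C11 are substituted. Protodesilylation of the diene or Lewis-acid degradation of the dienophile could then outrun bond formation. Bonding may also stop after C12–C13, or exo approach may compete.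
   - Fallback (sets out from 19 and 29, comes back at 31): The two bonds are made one after the other, which needs no s-cis diene.
     - A Mukaiyama–Michael addition (HNTf2 5 mol %, CH2Cl2, −78 °C, then dilute HCl) joins C12 to C13 anti to the OTBS group and gives the seco enone β-keto ester F1.
     - Cs2CO3 in MeCN then closes C14 onto C8 by an intramolecular 6-endo-trig Michael addition from the upper face of ring B (a sequential double Michael addition). This should give 31 together with the C12 epimer of 31 F2.
     - Both ketones lead to 32 in step 25.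

2. Step 25.
   - What may go wrong: Deprotonation may occur at C9 instead of C12. Enolisation may be slow because H12 is equatorial in the cycloadduct-derived epimer. Retro-Michael opening of the C13–C14 bond may occur from the enolate on warming.
   - Fallback (sets out from 15 and 29, comes back at 32): The enolate regiochemistry is fixed by a conjugate reduction, so there is no choice between H9 and H12.
     - Stille coupling of 15 with tributyl(1-ethoxyvinyl)stannane (Pd(PPh3)4, LiCl, THF, 60 °C) gives the 2-ethoxydiene F3, which lacks the C12 methyl group and is also a less hindered diene.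
     - EtAlCl2-promoted cycloaddition of F3 with 29 gives the enol ether adduct F4.
     - Dilute acid gives the C11 ketone with a C12 methylene group F5.
     - α-Methylenation (paraformaldehyde, i-Pr2NH·CF3CO2H, THF, reflux) can take place only at C12 and gives the exocyclic enone F6.
     - LiBH(s-Bu)3 at −78 °C puts hydride on the exocyclic CH2, leaving the C15 ketone, which is flanked by two quaternary carbons, alone. The regiodefined C11=C12 enolate is trapped with the pyridyl triflimide to give 32.

3. Step 22.
   - What may go wrong: Methanol may add in conjugate fashion, or the amine may degrade the doubly activated cyclobutenone, while it sits under the carbonylation conditions. Slow carbonylation would also force temperatures at which the ring opens.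
   - Fallback (sets out from 25, comes back at 29): The ester is introduced while the ring is still a deactivated push–pull system.
     - Carbonylation of 25 (PdCl2(PPh3)2, CO, MeOH, i-Pr2NEt) gives the β-methoxy keto ester F7, which is indifferent to methanol.
     - Me2CuLi (1.0 equiv, Et2O, −78 °C) replaces OMe by methyl through addition–elimination under aprotic conditions and gives the racemic dienophile F8.
     - Preparative HPLC on an immobilised amylose phase with hexane/EtOAc then delivers 29.

**Further compounds**

F1 | step 23 | seco enone β-keto ester (C12–C13 bond made, C8–C14 open; C12 and C14 not controlled) | COC(=O)C1C(=O)[C@@](C)(O[Si](C)(C)C(C)(C)C)[C@]1(C)C(C)C(=O)C=2[C@]34CC[C@H](OC(C)=O)C(C)(C)[C@H]3[C@H](CC=2C)OC4=O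
F2 | step 23 | C12 epimer of 31 | COC(=O)[C@@]12C(=O)[C@@](C)(O[Si](C)(C)C(C)(C)C)[C@]1(C)[C@@H](C)C(=O)[C@H]1[C@]34CC[C@H](OC(C)=O)C(C)(C)[C@H]3[C@H](C[C@@]12C)OC4=O
F3 | step 25 | AB-lactone 2-ethoxydiene without C12 methyl | C=C(OCC)C=1[C@]23CC[C@H](OC(C)=O)C(C)(C)[C@H]2[C@H](CC=1C)OC3=O
F4 | step 25 | 12-demethyl adduct, C9=C11 enol ethyl ether | COC(=O)[C@@]12C(=O)[C@@](C)(O[Si](C)(C)C(C)(C)C)[C@]1(C)CC(OCC)=C1[C@]34CC[C@H](OC(C)=O)C(C)(C)[C@H]3[C@H](C[C@@]12C)OC4=O
F5 | step 25 | 12-demethyl C11 ketone | COC(=O)[C@@]12C(=O)[C@@](C)(O[Si](C)(C)C(C)(C)C)[C@]1(C)CC(=O)[C@H]1[C@]34CC[C@H](OC(C)=O)C(C)(C)[C@H]3[C@H](C[C@@]12C)OC4=O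
F6 | step 25 | 12-methylene C11 ketone | COC(=O)[C@@]12C(=O)[C@@](C)(O[Si](C)(C)C(C)(C)C)[C@]1(C)C(=C)C(=O)[C@H]1[C@]34CC[C@H](OC(C)=O)C(C)(C)[C@H]3[C@H](C[C@@]12C)OC4=O
F7 | step 22 | rac-methyl 3-(tert-butyldimethylsilyloxy)-2-methoxy-3-methyl-4-oxocyclobut-1-ene-1-carboxylate | COC(=O)C1=C(OC)C(C)(O[Si](C)(C)C(C)(C)C)C1=O
F8 | step 22 | rac-methyl 3-(tert-butyldimethylsilyloxy)-2,3-dimethyl-4-oxocyclobut-1-ene-1-carboxylate | COC(=O)C1=C(C)C(C)(O[Si](C)(C)C(C)(C)C)C1=O
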